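Locants: unprimed atoms belong to the upper flavanone (benzo ring A, catechol ring B, pyranone ring C). Double-primed atoms belong to the lower one (benzo ring A'', pyranone ring C'', phenol ring B'').
Cuts, last-formed first: C2''–ring B''; O1–C2; C4–C4a; O1''–C2'' and C4a''–C4''; ring A'' itself at C8''–C8a'', C6''–C7'' and C4a''–C8a''; finally C3–C8'' and C2–C3.
Enabling feature: ring A'' is a phloroglucinol ring in which C8'' carries C3 and lies between C7''–O and C8a''–O1'', with C5''–O para to it. A siloxyalkyne (C8''≡C7''–OSi) and the four carbons of a 3-alkoxycyclobutenone (C8a''=O, C6'', C5''–OR, C4a'') deliver exactly this pattern.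
Forward: aldol chain (C2, C3, vinyl as latent C4) → siloxyalkyne → ring A'' → ring C'' as a chromone → ring A onto C4 → ring C → ring B'' onto C2'' → deprotection.
Stereochemistry: C2 comes from an auxiliary-controlled syn aldol (S carbinol) that is inverted once when ring C closes. C3 is set by equilibration to the 2,3-trans ketone, and C2'' by a chiral rhodium catalyst.

Key step: step 7

Assumption: 1, 2, 4, 13, 24 and 33 are taken as commercial. The (S)-biaryl diphosphine of step 19 is assumed to shield the chromone as it shields cyclohexenone-type enones (giving 2''S); if the sense is opposite, its antipode is used.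

Step 1
Reactants: 1 (S)-4-benzyl-1,3-oxazolidin-2-one; 2 (E)-but-2-enoyl chloride
Product: 3 (S)-4-benzyl-3-[(E)-but-2-enoyl]-1,3-oxazolidin-2-one
Conditions: n-BuLi, THF, −78 °C; then 2, −78 → 0 °C
Reagents that add atoms: none
Why: N-acylation of the lithiated oxazolidinone with an acid chloride is the standard entry to N-enoyl imides and touches no stereocenter.

Step 2
Reactants: 3 (S)-4-benzyl-3-[(E)-but-2-enoyl]-1,3-oxazolidin-2-one; 4 3,4-bis(benzyloxy)benzaldehyde
Product: 6 (S)-4-benzyl-3-{(2S)-2-[(S)-[3,4-bis(benzyloxy)phenyl](hydroxy)methyl]but-3-enoyl}-1,3-oxazolidin-2-one, via boron dienolate 5 (not isolated)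
Conditions: Bu2BOTf, Et3N, CH2Cl2, −78 → 0 °C; 4, −78 → 0 °C; H2O2, MeOH, pH 7 buffer, 0 °C
Reagents that add atoms: none
Why: In this deconjugative Evans syn aldol, γ-deprotonation of the boron-bound crotonyl imide gives (Z)-dienolate 5, which reacts at its α-carbon through a chair Zimmerman–Traxler transition state on the face away from the auxiliary benzyl group, so the carbinol carbon (future C2) is set as S and the vinyl-bearing carbon (future C3) syn to it.

Step 3
Reactants: 6 syn-aldol imide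
Product: 7 (S)-4-benzyl-3-{(2S)-2-[(S)-[3,4-bis(benzyloxy)phenyl](tert-butyldimethylsilyloxy)methyl]but-3-enoyl}-1,3-oxazolidin-2-one
Conditions: TBSOTf, 2,6-lutidine, CH2Cl2, −78 → 0 °C
Reagents that add atoms: tert-butyldimethylsilyl triflate, CC(C)(C)[Si](C)(C)OS(=O)(=O)C(F)(F)F
Why: O-silylation with a silyl triflate and a hindered pyridine is fast in the cold, blocks retro-aldol cleavage in the later basic steps and is too mild to ionize the electron-rich benzylic alcohol.

Step 4
Reactants: 7 silylated aldol imide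
Product: 8 (2S)-2-[(S)-[3,4-bis(benzyloxy)phenyl](tert-butyldimethylsilyloxy)methyl]but-3-enoic acid
Conditions: LiOH, H2O2, THF–H2O, 0 °C; Na2SO3; 1 M HCl to pH 4
Reagents that add atoms: hydrogen peroxide, OO
Why: In this hydroperoxide hydrolysis of an N-acyl oxazolidinone, the small and weakly basic hydroperoxide anion attacks the exocyclic carbonyl even in hindered aldol ethers, so the α-vinyl centre is neither epimerized nor conjugated and the auxiliary is recovered.

Step 5
Reactants: 8 butenoic acid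
Product: 9 methyl (2S)-2-[(S)-[3,4-bis(benzyloxy)phenyl](tert-butyldimethylsilyloxy)methyl]but-3-enoate
Conditions: TMSCHN2, toluene–MeOH, 0 °C
Reagents that add atoms: (trimethylsilyl)diazomethane, C[Si](C)(C)C=[N+]=[N-]
Why: Diazoalkane esterification needs neither added acid nor base, so the β,γ-unsaturated ester forms without double-bond migration.

Step 6
Reactants: 9 methyl ester
Product: 12 (3R,4S)-4-[3,4-bis(benzyloxy)phenyl]-4-(tert-butyldimethylsilyloxy)-3-ethenyl-1-(triisopropylsilyloxy)but-1-yne, via dibromo enolate 10 (not isolated), via lithium ynolate 11 (not isolated)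
Conditions: CH2Br2, LiTMP (from TMPH, n-BuLi), THF, −90 °C; 9; LiHMDS, −78 °C; n-BuLi, −78 → 0 °C; TIPSOTf, −78 → 0 °C
Reagents that add atoms: dibromomethane, BrCBr; triisopropylsilyl triflate, CC(C)[Si](OS(=O)(=O)C(F)(F)F)(C(C)C)C(C)C
Why: This is a Kowalski ester homologation stopped at the ynolate, in which preformed LiCHBr2 adds to the ester, deprotonation gives 10, bromine–lithium exchange triggers a carbenoid 1,2-shift that moves C3 with retention onto the new carbon (C8'') to give 11, and the bulky silyl triflate traps 11 on oxygen rather than on carbon.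

Step 7
Reactants: 12 siloxyalkyne; 13 3-ethoxycyclobut-2-en-1-one
Product: 17 2-[(1S,2R)-1-[3,4-bis(benzyloxy)phenyl]-1-(tert-butyldimethylsilyloxy)but-3-en-2-yl]-5-ethoxy-3-(triisopropylsilyloxy)phenol, via ethoxyvinylketene 14 (not isolated), via vinylcyclobutenone 15 (not isolated), via dienylketene 16 (not isolated)
Conditions: toluene, 80 → 120 °C, sealed vessel, 13 (1.3 equiv) added slowly
Reagents that add atoms: none
Why: In this Danheiser benzannulation, heat opens 13 by 4π electrocyclic cleavage to vinylketene 14, whose carbonyl carbon (future C8a'') is attacked by the nucleophilic, side-chain-bearing alkyne carbon of 12 (C8'') in a [2+2] cycloaddition that also joins C6'' to C7'' and gives the four-membered ring of 15. A second 4π opening turns 15 into dienylketene 16, and ring A'' closes by thermal 6π electrocyclization between C8a'' and C4a'', followed by tautomerization of the cyclohexadienone to the phenol. The closest known reaction is the benzannulation of cyclobutenones with triisopropylsiloxyalkynes obtained by ester homologation, including alkynes branched at the propargylic carbon. No lasting stereocenter is created, since the sp3 ring carbon of 15 becomes planar again, and C2 and C3 lie outside the reacting π system and are carried through unchanged. The selectivity needed is regiochemical and the oxygen-polarized alkyne secures it, because only the carbon β to the siloxy group is nucleophilic, so the side chain ends between the free hydroxyl (O1'') and the silyl ether (O7'') with the ethoxy group (O5'') para to it. Slow addition of 13 keeps the ketene concentration low, which limits ketene dimerization and acylation of the product phenol.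

Step 8
Reactants: 17 ring A'' phenol
Product: 18 3-[(1S,2R)-1-[3,4-bis(benzyloxy)phenyl]-1-(tert-butyldimethylsilyloxy)but-3-en-2-yl]-6-ethoxy-2-hydroxy-4-(triisopropylsilyloxy)benzaldehyde
Conditions: MgCl2, Et3N, (CH2O)n, THF, reflux; cold 0.5 M HCl
Reagents that add atoms: paraformaldehyde (as formaldehyde), C=O
Why: In the Casnati–Skattebøl ortho-formylation the magnesium phenoxide delivers formaldehyde only to the position ortho to the free hydroxyl, which here is C4a'' alone, so C6'' next to the silyl ether stays untouched and no Lewis acid strong enough to ionize C2 is present.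

Step 9
Reactants: 18 salicylaldehyde
Product: 19 1-{3-[(1S,2R)-1-[3,4-bis(benzyloxy)phenyl]-1-(tert-butyldimethylsilyloxy)but-3-en-2-yl]-6-ethoxy-2-hydroxy-4-(triisopropylsilyloxy)phenyl}prop-2-yn-1-ol (both carbinol epimers)
Conditions: HC≡CMgBr (3 equiv), THF, 0 °C → rt; H2O
Reagents that add atoms: ethynylmagnesium bromide, C#C[Mg]Br
Why: This is a Grignard 1,2-addition in which the first equivalent deprotonates the phenol and the excess adds to the aldehyde, the silyl ethers are inert, and the new carbinol centre needs no control because it is oxidized next.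

Step 10
Reactants: 19 propargylic alcohol
Product: 21 8-[(1S,2R)-1-[3,4-bis(benzyloxy)phenyl]-1-(tert-butyldimethylsilyloxy)but-3-en-2-yl]-5-ethoxy-7-(triisopropylsilyloxy)-4H-chromen-4-one, via ynone 20 (not isolated)
Conditions: MnO2, CH2Cl2, rt; filter; DMAP (20 mol %), CH2Cl2, rt
Reagents that add atoms: none
Why: MnO2 oxidation of the doubly activated (benzylic and propargylic) alcohol gives o-hydroxyaryl ynone 20, and nucleophilic catalysis by DMAP steers the phenol to the unsubstituted β-carbon in a 6-endo-dig oxa-Michael cyclization that closes ring C'' as a chromone rather than an aurone.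

Step 11
Reactants: 21 silyloxychromone
Product: 22 7-(benzyloxy)-8-[(1S,2R)-1-[3,4-bis(benzyloxy)phenyl]-1-(tert-butyldimethylsilyloxy)but-3-en-2-yl]-5-ethoxy-4H-chromen-4-one
Conditions: CsF, BnBr, DMF, rt
Reagents that add atoms: benzyl bromide, BrCc1ccccc1
Why: In this one-pot fluoride desilylation and Williamson benzylation, the aryl silyl ether para to the chromone carbonyl releases a stabilized phenoxide far faster than the hindered secondary alkyl silyl ether reacts, so O7'' is capped and cannot compete later for C2.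

Step 12
Reactants: 22 vinyl chromone
Product: 23 (2R,3S)-2-[7-(benzyloxy)-5-ethoxy-4-oxo-4H-chromen-8-yl]-3-[3,4-bis(benzyloxy)phenyl]-3-(tert-butyldimethylsilyloxy)propanal
Conditions: OsO4 (2 mol %), NaIO4, 2,6-lutidine, dioxane–H2O, rt
Reagents that add atoms: osmium tetroxide, O=[Os](=O)(=O)=O; sodium periodate, [Na+].[O-]I(=O)(=O)=O
Why: In the Lemieux–Johnson cleavage OsO4 picks the monosubstituted alkene over the push–pull C2''=C3'' bond of the pyrone and over the electron-rich arenes that ozone would attack, and the lutidine buffer protects the enolizable aldehyde.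

Step 13
Reactants: 24 1,3,5-tris(benzyloxy)benzene
Product: 25 2-bromo-1,3,5-tris(benzyloxy)benzene
Conditions: NBS, CH2Cl2, −78 → 0 °C
Reagents that add atoms: N-bromosuccinimide, O=C1CCC(=O)N1Br
Why: Electrophilic aromatic bromination of this symmetrical, strongly activated arene stops at the monobromide in the cold, and all three free positions are equivalent.

Step 14
Reactants: 25 2-bromo-1,3,5-tris(benzyloxy)benzene; 23 aldehyde
Product: 27 2-[7-(benzyloxy)-5-ethoxy-4-oxo-4H-chromen-8-yl]-3-[3,4-bis(benzyloxy)phenyl]-3-(tert-butyldimethylsilyloxy)-1-[2,4,6-tris(benzyloxy)phenyl]propan-1-ol (C2 and C3 as in 23; both C4 epimers), via aryllithium 26 (not isolated)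
Conditions: 25, n-BuLi, THF, −78 °C; then 23, −78 °C; pH 7 buffer at −78 °C
Reagents that add atoms: none
Why: After bromine–lithium exchange, the 1,2-addition of the aryllithium at −78 °C favours the aldehyde, which is far more electrophilic than the vinylogous-ester carbonyl or C2'' of the chromone, while the cold quench prevents silyl migration and the C4 carbinol centre is removed in the next step.

Step 15
Reactants: 27 carbinol
Product: 28 (2R,3S)-2-[7-(benzyloxy)-5-ethoxy-4-oxo-4H-chromen-8-yl]-3-[3,4-bis(benzyloxy)phenyl]-3-(tert-butyldimethylsilyloxy)-1-[2,4,6-tris(benzyloxy)phenyl]propan-1-one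
Conditions: Dess–Martin periodinane, NaHCO3, CH2Cl2, 0 °C → rt
Reagents that add atoms: none
Why: The Dess–Martin oxidation handles hindered benzylic alcohols under buffered, near-neutral conditions that spare the β-silyloxy group and the benzyl ethers.

Step 16
Reactants: 28 ketone
Product: 29 (2R,3S)-2-[7-(benzyloxy)-5-ethoxy-4-oxo-4H-chromen-8-yl]-1-[2,4-bis(benzyloxy)-6-hydroxyphenyl]-3-[3,4-bis(benzyloxy)phenyl]-3-(tert-butyldimethylsilyloxy)propan-1-one
Conditions: MgBr2·OEt2 (3 equiv), toluene–Et2O, rt → 50 °C; H2O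
Reagents that add atoms: none
Why: In this chelation-controlled ether cleavage MgBr2 bridges the C4 carbonyl and one of the two equivalent ortho benzyloxy oxygens so that bromide removes only that benzyl group, while unchelated benzyl ethers, the much less SN2-reactive peri ethyl ether and the silyl ether remain.

Step 17
Reactants: 29 phenol ketone
Product: 30 (2R,3S)-2-[7-(benzyloxy)-5-ethoxy-4-oxo-4H-chromen-8-yl]-1-[2,4-bis(benzyloxy)-6-hydroxyphenyl]-3-[3,4-bis(benzyloxy)phenyl]-3-hydroxypropan-1-one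
Conditions: HF·pyridine, pyridine, THF, 0 °C → rt
Reagents that add atoms: none
Why: Fluoride desilylation in a pyridine-buffered medium avoids the retro-aldol and β-elimination pathways of basic fluoride and is not acidic enough to ionize the benzylic alcohol.

Step 18
Reactants: 30 hydroxy ketone
Product: 32 (2R,3S)-5,7-bis(benzyloxy)-3-[7-(benzyloxy)-5-ethoxy-4-oxo-4H-chromen-8-yl]-2-[3,4-bis(benzyloxy)phenyl]chroman-4-one, via cis-flavanone 31 (not isolated)
Conditions: PPh3, DIAD, toluene, 0 °C; then Et3N, MeOH, rt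
Reagents that add atoms: none
Why: In this intramolecular Mitsunobu etherification the oxyphosphonium salt of the S carbinol is displaced from the rear by the ring A phenol (6-exo-tet), giving 2R in the 2,3-cis flavanone 31, whose C3–H (α to the ketone and benzylic) is then equilibrated through the enol by the weak amine in a protic medium to the diequatorial 2,3-trans isomer (3S) without opening ring C.

Step 19
Reactants: 32 flavanone–chromone; 33 4-(benzyloxy)phenylboronic acid
Product: 34 (2R,3S)-5,7-bis(benzyloxy)-3-{(2S)-7-(benzyloxy)-2-[4-(benzyloxy)phenyl]-5-ethoxy-4-oxochroman-8-yl}-2-[3,4-bis(benzyloxy)phenyl]chroman-4-one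
Conditions: [Rh(OH)(cod)]2 (3 mol %), (S)-2,2'-bis[bis(3,4,5-trifluorophenyl)phosphino]-6,6'-dimethoxybiphenyl, 33 (3 equiv), toluene–H2O, rt → 40 °C
Reagents that add atoms: none
Why: In this Hayashi–Miyaura asymmetric 1,4-addition to a chromone, the aryl-rhodium species inserts the C2''=C3'' bond on the face left open by the (S)-diphosphine, which sets C2'' as S under catalyst control, and hydrolysis of the rhodium enolate needs no added base, so neither flavanone is opened.

Step 20
Reactants: 34 hexabenzyl ethyl ether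
Product: 35 (2R,3S)-7-(benzyloxy)-3-{(2S)-7-(benzyloxy)-2-[4-(benzyloxy)phenyl]-5-hydroxy-4-oxochroman-8-yl}-2-[3,4-bis(benzyloxy)phenyl]-5-hydroxychroman-4-one
Conditions: BCl3 (2.5 equiv), CH2Cl2, −78 → 0 °C; H2O
Reagents that add atoms: none
Why: In this chelation-assisted ether cleavage, roughly one BCl3 per carbonyl locks each ketone to its peri alkoxy oxygen, so chloride removes the 5''-ethyl and 5-benzyl groups in the cold, and any further benzyl loss is harmless because the last step removes them all.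

Step 21
Reactants: 35 pentabenzyl ether
Product: 36 (2R,3S)-2-(3,4-dihydroxyphenyl)-3-[(2S)-5,7-dihydroxy-2-(4-hydroxyphenyl)-4-oxochroman-8-yl]-5,7-dihydroxychroman-4-one (CNP0105436.2)
Conditions: H2 (1 atm), 10% Pd/C, EtOAc–MeOH, rt
Reagents that add atoms: none
Why: Catalytic hydrogenolysis of aryl benzyl ethers is neutral, leaves the hydrogen-bonded aryl ketones alone and cannot epimerize C2, C3 or C2''.

Compound list
1 | (S)-4-benzyl-1,3-oxazolidin-2-one | O=C1N[C@@H](Cc2ccccc2)CO1 | starting material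
2 | (E)-but-2-enoyl chloride | C/C=C/C(=O)Cl | starting material
3 | (S)-4-benzyl-3-[(E)-but-2-enoyl]-1,3-oxazolidin-2-one | C/C=C/C(=O)N1[C@@H](Cc2ccccc2)COC1=O | intermediate
4 | 3,4-bis(benzyloxy)benzaldehyde | O=Cc1ccc(OCc2ccccc2)c(OCc2ccccc2)c1 | starting material
5 | di-n-butylboron (Z)-dienolate of 3 | C=C/C=C(\OB(CCCC)CCCC)N1[C@@H](Cc2ccccc2)COC1=O | intermediate
6 | syn-aldol imide, (2S) and (S)-carbinol | O=C1OC[C@H](Cc2ccccc2)N1C(=O)[C@@H](C=C)[C@H](O)c1ccc(OCc2ccccc2)c(OCc2ccccc2)c1 | intermediate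
7 | tert-butyldimethylsilyl ether of 6 | O=C1OC[C@H](Cc2ccccc2)N1C(=O)[C@@H](C=C)[C@H](O[Si](C)(C)C(C)(C)C)c1ccc(OCc2ccccc2)c(OCc2ccccc2)c1 | intermediate
8 | (2S)-2-[(S)-[3,4-bis(benzyloxy)phenyl](tert-butyldimethylsilyloxy)methyl]but-3-enoic acid | OC(=O)[C@@H](C=C)[C@H](O[Si](C)(C)C(C)(C)C)c1ccc(OCc2ccccc2)c(OCc2ccccc2)c1 | intermediate
9 | methyl ester of 8 | COC(=O)[C@@H](C=C)[C@H](O[Si](C)(C)C(C)(C)C)c1ccc(OCc2ccccc2)c(OCc2ccccc2)c1 | intermediate
10 | lithium enolate of the dibromomethyl ketone from 9 | [Li]OC(=C(Br)Br)[C@@H](C=C)[C@H](O[Si](C)(C)C(C)(C)C)c1ccc(OCc2ccccc2)c(OCc2ccccc2)c1 | intermediate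
11 | lithium ynolate | [Li]OC#C[C@@H](C=C)[C@H](O[Si](C)(C)C(C)(C)C)c1ccc(OCc2ccccc2)c(OCc2ccccc2)c1 | intermediate
12 | (3R,4S)-4-[3,4-bis(benzyloxy)phenyl]-4-(tert-butyldimethylsilyloxy)-3-ethenyl-1-(triisopropylsilyloxy)but-1-yne | CC(C)[Si](C(C)C)(C(C)C)OC#C[C@@H](C=C)[C@H](O[Si](C)(C)C(C)(C)C)c1ccc(OCc2ccccc2)c(OCc2ccccc2)c1 | intermediate
13 | 3-ethoxycyclobut-2-en-1-one | CCOC1=CC(=O)C1 | starting material
14 | 3-ethoxybuta-1,3-dien-1-one (ethoxyvinylketene) | CCOC(=C)C=C=O | intermediate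
15 | 4-(1-ethoxyethenyl)-3-(triisopropylsilyloxy)cyclobut-2-en-1-one bearing the C3 side chain at its C2 | CCOC(=C)C1C(=O)C([C@@H](C=C)[C@H](O[Si](C)(C)C(C)(C)C)c2ccc(OCc3ccccc3)c(OCc3ccccc3)c2)=C1O[Si](C(C)C)(C(C)C)C(C)C | intermediate
16 | dienylketene from ring opening of 15 | CCOC(=C)C=C(O[Si](C(C)C)(C(C)C)C(C)C)C(=C=O)[C@@H](C=C)[C@H](O[Si](C)(C)C(C)(C)C)c1ccc(OCc2ccccc2)c(OCc2ccccc2)c1 | intermediate
17 | 2-[(1S,2R)-1-[3,4-bis(benzyloxy)phenyl]-1-(tert-butyldimethylsilyloxy)but-3-en-2-yl]-5-ethoxy-3-(triisopropylsilyloxy)phenol | CCOc1cc(O)c([C@@H](C=C)[C@H](O[Si](C)(C)C(C)(C)C)c2ccc(OCc3ccccc3)c(OCc3ccccc3)c2)c(O[Si](C(C)C)(C(C)C)C(C)C)c1 | intermediate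
18 | salicylaldehyde (formyl at C4a'') | CCOc1cc(O[Si](C(C)C)(C(C)C)C(C)C)c([C@@H](C=C)[C@H](O[Si](C)(C)C(C)(C)C)c2ccc(OCc3ccccc3)c(OCc3ccccc3)c2)c(O)c1C=O | intermediate
19 | propargylic alcohol (both carbinol epimers) | CCOc1cc(O[Si](C(C)C)(C(C)C)C(C)C)c([C@@H](C=C)[C@H](O[Si](C)(C)C(C)(C)C)c2ccc(OCc3ccccc3)c(OCc3ccccc3)c2)c(O)c1C(O)C#C | intermediate
20 | o-hydroxyaryl ynone | CCOc1cc(O[Si](C(C)C)(C(C)C)C(C)C)c([C@@H](C=C)[C@H](O[Si](C)(C)C(C)(C)C)c2ccc(OCc3ccccc3)c(OCc3ccccc3)c2)c(O)c1C(=O)C#C | intermediate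
21 | 5-ethoxy-7-(triisopropylsilyloxy)chromone with the (1S,2R) side chain at C8'' | CCOc1cc(O[Si](C(C)C)(C(C)C)C(C)C)c([C@@H](C=C)[C@H](O[Si](C)(C)C(C)(C)C)c2ccc(OCc3ccccc3)c(OCc3ccccc3)c2)c2occc(=O)c12 | intermediate
22 | 7-(benzyloxy)-5-ethoxychromone with the (1S,2R) side chain at C8'' | CCOc1cc(OCc2ccccc2)c([C@@H](C=C)[C@H](O[Si](C)(C)C(C)(C)C)c2ccc(OCc3ccccc3)c(OCc3ccccc3)c2)c2occc(=O)c12 | intermediate
23 | (2R,3S)-2-[7-(benzyloxy)-5-ethoxy-4-oxo-4H-chromen-8-yl]-3-[3,4-bis(benzyloxy)phenyl]-3-(tert-butyldimethylsilyloxy)propanal | CCOc1cc(OCc2ccccc2)c([C@@H](C=O)[C@H](O[Si](C)(C)C(C)(C)C)c2ccc(OCc3ccccc3)c(OCc3ccccc3)c2)c2occc(=O)c12 | intermediate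
24 | 1,3,5-tris(benzyloxy)benzene | c1ccc(COc2cc(OCc3ccccc3)cc(OCc3ccccc3)c2)cc1 | starting material
25 | 2-bromo-1,3,5-tris(benzyloxy)benzene | Brc1c(OCc2ccccc2)cc(OCc2ccccc2)cc1OCc1ccccc1 | intermediate
26 | 2,4,6-tris(benzyloxy)phenyllithium | [Li]c1c(OCc2ccccc2)cc(OCc2ccccc2)cc1OCc1ccccc1 | intermediate
27 | C4 carbinol (both C4 epimers) | CCOc1cc(OCc2ccccc2)c([C@@H](C(O)c2c(OCc3ccccc3)cc(OCc3ccccc3)cc2OCc2ccccc2)[C@H](O[Si](C)(C)C(C)(C)C)c2ccc(OCc3ccccc3)c(OCc3ccccc3)c2)c2occc(=O)c12 | intermediate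
28 | (2R,3S) C4 ketone, ring A tribenzyl ether | CCOc1cc(OCc2ccccc2)c([C@@H](C(=O)c2c(OCc3ccccc3)cc(OCc3ccccc3)cc2OCc2ccccc2)[C@H](O[Si](C)(C)C(C)(C)C)c2ccc(OCc3ccccc3)c(OCc3ccccc3)c2)c2occc(=O)c12 | intermediate
29 | (2R,3S) C4 ketone with free ortho phenol on ring A | CCOc1cc(OCc2ccccc2)c([C@@H](C(=O)c2c(O)cc(OCc3ccccc3)cc2OCc2ccccc2)[C@H](O[Si](C)(C)C(C)(C)C)c2ccc(OCc3ccccc3)c(OCc3ccccc3)c2)c2occc(=O)c12 | intermediate
30 | (2R,3S) β-hydroxy ketone | CCOc1cc(OCc2ccccc2)c([C@@H](C(=O)c2c(O)cc(OCc3ccccc3)cc2OCc2ccccc2)[C@H](O)c2ccc(OCc3ccccc3)c(OCc3ccccc3)c2)c2occc(=O)c12 | intermediate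
31 | (2R,3R)-cis flavanone–chromone | CCOc1cc(OCc2ccccc2)c([C@H]2C(=O)c3c(OCc4ccccc4)cc(OCc4ccccc4)cc3O[C@H]2c2ccc(OCc3ccccc3)c(OCc3ccccc3)c2)c2occc(=O)c12 | intermediate
32 | (2R,3S)-trans flavanone–chromone | CCOc1cc(OCc2ccccc2)c([C@@H]2C(=O)c3c(OCc4ccccc4)cc(OCc4ccccc4)cc3O[C@H]2c2ccc(OCc3ccccc3)c(OCc3ccccc3)c2)c2occc(=O)c12 | intermediate
33 | 4-(benzyloxy)phenylboronic acid | OB(O)c1ccc(OCc2ccccc2)cc1 | starting material
34 | (2R,3S,2''S) biflavanone, hexabenzyl 5''-ethyl ether | CCOc1cc(OCc2ccccc2)c([C@@H]2C(=O)c3c(OCc4ccccc4)cc(OCc4ccccc4)cc3O[C@H]2c2ccc(OCc3ccccc3)c(OCc3ccccc3)c2)c2O[C@H](c3ccc(OCc4ccccc4)cc3)CC(=O)c12 | intermediate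
35 | (2R,3S,2''S) biflavanone, pentabenzyl ether with free 5-OH and 5''-OH | Oc1cc(OCc2ccccc2)c([C@@H]2C(=O)c3c(O)cc(OCc4ccccc4)cc3O[C@H]2c2ccc(OCc3ccccc3)c(OCc3ccccc3)c2)c2O[C@H](c3ccc(OCc4ccccc4)cc3)CC(=O)c12 | intermediate
36 | (2R,3S)-2-(3,4-dihydroxyphenyl)-3-[(2S)-5,7-dihydroxy-2-(4-hydroxyphenyl)-4-oxochroman-8-yl]-5,7-dihydroxychroman-4-one | O=C1C[C@@H](c2ccc(O)cc2)Oc2c1c(O)cc(O)c2[C@@H]1C(=O)c2c(O)cc(O)cc2O[C@H]1c1ccc(O)c(O)c1 | target

Total step count: 21. Longest linear sequence: 20 (steps 1–12 and 14–21); step 13 is a one-step side branch.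

Steps most likely to fail

Step 6. The C3–H of ester 9 is allylic and α to the carbonyl, so proton abstraction by the carbenoid or by residual amide base may compete with carbonyl addition. That would lead on to double-bond migration or loss of silanolate. The fallback sets out from 9 and comes back at ynolate 11, and hence at 12, without any ester enolate chemistry.
- DIBAL-H in toluene at −78 °C should reduce 9 to (2S)-2-[(S)-[3,4-bis(benzyloxy)phenyl](tert-butyldimethylsilyloxy)methyl]but-3-enal F1, which is used crude.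
- Corey–Fuchs olefination (CBr4, PPh3, CH2Cl2, 0 °C) should give the 1,1-dibromoalkene F2.
- n-BuLi (2 equiv, THF, −78 °C) should convert F2 into the lithium acetylide F3.
- F3 is oxidized in the same flask with lithium tert-butyl peroxide (t-BuOOH, LiHMDS) to 11, and TIPSOTf then gives 12.

Step 14. Both partners are crowded, so addition may be slow. Enolization of the α-aryl aldehyde by the basic aryllithium may then take over, followed by loss of silanolate. The fallback sets out from 23 and 24 and comes back at 27. Iodination of 24 with N-iodosuccinimide (CH2Cl2, 0 °C) should give 2-iodo-1,3,5-tris(benzyloxy)benzene F4. F4 is coupled with 23 in a Nozaki–Hiyama–Kishi reaction (CrCl2, catalytic NiCl2, DMF, rt). The organochromium nucleophile is non-basic and reacts only with aldehydes, so the chromone and the acidic C3–H are left alone.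

Step 18. Two processes would erode the C2 configuration:
- ionization of the electron-rich benzylic oxyphosphonium salt;
- E1cB dehydration across C2–C3, followed by unselective oxa-Michael closure.

The fallback sets out from 22 and comes back at 31, and hence at 32. It forms O1–C2 before any carbonyl flanks C3.
- HF·pyridine should free the homoallylic benzylic alcohol F5.
- An intermolecular Mitsunobu reaction with commercial 3,5-bis(benzyloxy)phenol (PPh3, DIAD, toluene, 0 °C) should give, with inversion, the aryl ether F6.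
- Lemieux–Johnson cleavage should give the aldehyde F7.
- Pinnick oxidation (NaClO2, NaH2PO4, 2-methylbut-2-ene) should give the acid F8.
- Intramolecular Friedel–Crafts acylation through the mixed anhydride (trifluoroacetic anhydride, CH2Cl2, 0 °C) should close C4–C4a ortho to the aryloxy oxygen and give 31.
- Et3N in MeOH equilibrates 31 to 32. Steps 13–17 are then not needed.

Further compounds
F1 | step 6 | (2S)-2-[(S)-[3,4-bis(benzyloxy)phenyl](tert-butyldimethylsilyloxy)methyl]but-3-enal | O=C[C@@H](C=C)[C@H](O[Si](C)(C)C(C)(C)C)c1ccc(OCc2ccccc2)c(OCc2ccccc2)c1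
F2 | step 6 | 1,1-dibromoalkene from F1 (configuration as in 9) | BrC(Br)=C[C@@H](C=C)[C@H](O[Si](C)(C)C(C)(C)C)c1ccc(OCc2ccccc2)c(OCc2ccccc2)c1
F3 | step 6 | lithium acetylide from F2 (configuration as in 12) | [Li]C#C[C@@H](C=C)[C@H](O[Si](C)(C)C(C)(C)C)c1ccc(OCc2ccccc2)c(OCc2ccccc2)c1
F4 | step 14 | 2-iodo-1,3,5-tris(benzyloxy)benzene | Ic1c(OCc2ccccc2)cc(OCc2ccccc2)cc1OCc1ccccc1
F5 | step 18 | 7-(benzyloxy)-8-[(1S,2R)-1-[3,4-bis(benzyloxy)phenyl]-1-hydroxybut-3-en-2-yl]-5-ethoxy-4H-chromen-4-one | CCOc1cc(OCc2ccccc2)c([C@@H](C=C)[C@H](O)c2ccc(OCc3ccccc3)c(OCc3ccccc3)c2)c2occc(=O)c12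
F6 | step 18 | 7-(benzyloxy)-8-[(1R,2R)-1-[3,5-bis(benzyloxy)phenoxy]-1-[3,4-bis(benzyloxy)phenyl]but-3-en-2-yl]-5-ethoxy-4H-chromen-4-one | CCOc1cc(OCc2ccccc2)c([C@@H](C=C)[C@@H](Oc2cc(OCc3ccccc3)cc(OCc3ccccc3)c2)c2ccc(OCc3ccccc3)c(OCc3ccccc3)c2)c2occc(=O)c12
F7 | step 18 | (2R,3R)-2-[7-(benzyloxy)-5-ethoxy-4-oxo-4H-chromen-8-yl]-3-[3,5-bis(benzyloxy)phenoxy]-3-[3,4-bis(benzyloxy)phenyl]propanal | CCOc1cc(OCc2ccccc2)c([C@@H](C=O)[C@@H](Oc2cc(OCc3ccccc3)cc(OCc3ccccc3)c2)c2ccc(OCc3ccccc3)c(OCc3ccccc3)c2)c2occc(=O)c12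
F8 | step 18 | (2R,3R)-2-[7-(benzyloxy)-5-ethoxy-4-oxo-4H-chromen-8-yl]-3-[3,5-bis(benzyloxy)phenoxy]-3-[3,4-bis(benzyloxy)phenyl]propanoic acid | CCOc1cc(OCc2ccccc2)c([C@@H](C(=O)O)[C@@H](Oc2cc(OCc3ccccc3)cc(OCc3ccccc3)c2)c2ccc(OCc3ccccc3)c(OCc3ccccc3)c2)c2occc(=O)c12
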